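The runs are simulated from invented constants; noise was put on by code.

**The vessel.** Your stirred vessel takes starting material at a steady rate while gas, held at its saturation level, passes into solution as reagent.

the same everywhere: gas 36 mM (held)

| run | starting material | remark | time |
|---|---|---|---|
| violet | 0.095 M (fed, over 3.0 min) | run made earlier |  |
| amber | 0.14 M (fed, over 3.0 min) | run made earlier |  |
| elm | 0.19 M (fed, over 3.0 min) |  | 12 min |
| larch | 0.19 M (fed, over 4.0 min) |  | 12 min |
| oak | 0.19 M (fed, over 6.0 min) |  | 12 min |
| cedar | 0.19 M (fed, over 10 min) |  | 12 min |

- violet (time / min: target / %): 0.833: 0.7; 2.00: 7.8; 4.00: 38.1; 10.0: 93.2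
- amber (time / min: target / %): 1.33: 1.9; 3.00: 19.4; 6.00: 60.5; 10.0: 92.3

(each reading ± 0.5 percentage points)

- at the start none of reagent is dissolved
- the analysis behind the earlier runs scatters by 0.5 percentage points, standard deviation
- reactions considered so far: gas <-> reagent; starting material + reagent -> intermediate; intermediate -> target
- percentages count the whole charge, also what has not yet gone in
- "hardly changes" means that all values lie within two and a half points (for a concentration: within two and a half percent of the largest)

1. amount of target at the end, in percent of the starting material charged for elm, larch, oak, cedar, in this order
2. how the row runs (hardly changes / falls all the way / falls, then rises / rises all the way / rises, then falls)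

**End and pace.** The readings head towards the whole charge as target, so watch the shortfall, the part of the charge not yet target. Late in amber it falls from 39.5 % at 6.00 min to 7.70 % at 10.0 min. Read as a pseudo-first-order tail, this gives the tail rate, the fractional fall of the shortfall per minute, of 0.409 min⁻¹.

**Turned round.** What would make the row anything but falling? Stretching the feed from 3.0 min to 10 min delays the average entry of the charge by 3.50 min, which on this estimate multiplies the shortfall by the exponential of tail rate times delay, 4.18. My own reckoning carries amber's shortfall on to 12 min, giving 3.40 %, as a stand-in for elm. The estimate then has cedar trailing elm by 11 percentage points, and a row that hardly changes must fit that gap into two and a half points. A rising row needs slower feeding, at this charge and end time, to gain more than the delay costs. Yet going from violet to amber raises the charge 1.47-fold and the shortfall at 10.0 min by a reading of 1.13, less than the delay factor.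

**The forecast.** It gives 94.5 %, 93.7 %, 91.5 % and 78 %, so falls all the way. Its ground: “the lost reaction time dominates”. My cedar value is 85.8 %, and the forecast lies below it.

**The flask.** The row comes out at 95.3 %, 94.8 %, 92.9 % and 82.5 %: falls all the way.

    gas ⇌ reagent, rate k1*(csat - [reagent]) (kL = 0.0180 s⁻¹)
    starting material + reagent → intermediate (k = 0.750 L mol⁻¹ s⁻¹)
    intermediate → target (k = 0.00710 s⁻¹)

Cedar at 12.0 min still holds 15.9 % as intermediate and 1.56 % as starting material. Now put the tail rate to oak: its feed delays the charge by 1.50 min, a factor 1.85 on elm's shortfall of 4.70 %, which reckons oak's target at 91.3 %. Oak stands at 92.9 %.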